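**Retrosynthetic overview**
- The C6–C7 bond is made last but one, by Stille coupling of a ring-bound Z enol triflate (C7) with a Z vinylstannane (C1–C6); both alkene geometries (7Z, 5Z) are fixed before the coupling, and the silyl ether is removed last.
- The triflate comes from α'-formylation of 2-chloro-4-silyloxy-4-(Z-oct-2-enyl)cyclopent-2-enone, itself obtained from a 2-chloro-3-ethoxy enone by Stork–Danheiser carbonyl transposition.
- The 14Z alkene comes from a Wittig reaction on an aldehyde unmasked from a butenyl group; the C10 chlorine comes from chlorination of the vinylogous ester.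
- Key step: the C12–C13 bond and the only stereocentre are set by rhodium-carbenoid O–H insertion followed by [3,3]-sigmatropic (Claisen) rearrangement between 5-diazo-3-ethoxycyclopent-2-enone and (S)-but-3-en-2-ol; the bought stereocentre is relayed to C12 and then becomes sp2.
- Rings: the only ring is bought as 3-ethoxycyclopent-2-en-1-one and kept throughout; no ring is formed.

Assumption: prostanoid numbering (C1 = ester carbon, C20 = chain end) is used for target atoms, and (S)-but-3-en-2-ol is bought enantiopure.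

**Step 1**
Reactants: 1 3-ethoxycyclopent-2-en-1-one
Product: 3 5-diazo-3-ethoxycyclopent-2-en-1-one, via trifluoroacetyl ketone 2 (not isolated)
Conditions: LiN(SiMe3)2, THF, −78 °C; CF3CO2CH2CF3; aq HCl work-up; then MsN3, Et3N, H2O (1 equiv), MeCN, rt
Reagents that add atoms: methanesulfonyl azide, CS(=O)(=O)N=[N+]=[N-]
Why: Kinetic α'-deprotonation of the vinylogous ester, Claisen trifluoroacetylation and detrifluoroacetylative diazo transfer (Danheiser variant of the Regitz reaction) place the diazo group at C5 only; no stereocentre is formed.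

**Step 2**
Reactants: 3 5-diazo-3-ethoxycyclopent-2-en-1-one; 4 (S)-but-3-en-2-ol
Product: 7 (5S)-5-[(2E)-but-2-en-1-yl]-3-ethoxy-5-hydroxycyclopent-2-en-1-one, via hydroxy dienyl ether 5 (not isolated), via unconjugated ketol 6 (not isolated)
Conditions: Rh2(OAc)4 (1 mol %), 4 (1.3 equiv), benzene, 80 °C, 3 added over 1 h; then DBU (0.1 equiv), rt
Reagents that add atoms: none
Why: The rhodium carbenoid inserts into the O–H bond of 4 to give the ring-locked hydroxy enol allyl ether 5, which undergoes a [3,3]-sigmatropic Claisen rearrangement through a chair with the methyl group equatorial, so the C–O stereocentre of 4 is relayed suprafacially to the new quaternary carbinol carbon (the future 12R centre) while itself becoming part of an E alkene, and DBU then moves the enol ether double bond into conjugation.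

**Step 3**
Reactants: 7 (5S)-5-[(2E)-but-2-en-1-yl]-3-ethoxy-5-hydroxycyclopent-2-en-1-one
Product: 8 (5S)-5-[(2E)-but-2-en-1-yl]-2-chloro-3-ethoxy-5-hydroxycyclopent-2-en-1-one
Conditions: NCS, CH2Cl2, 0 °C → rt
Reagents that add atoms: N-chlorosuccinimide, O=C1CCC(=O)N1Cl
Why: The α-carbon of the vinylogous ester (future C10) is its nucleophilic enol-ether β-position, so electrophilic chlorination occurs there and not at the isolated alkene; the stereocentre is untouched.

**Step 4**
Reactants: 8 (5S)-5-[(2E)-but-2-en-1-yl]-2-chloro-3-ethoxy-5-hydroxycyclopent-2-en-1-one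
Product: 9 (5S)-5-[(2E)-but-2-en-1-yl]-2-chloro-3-ethoxy-5-(triethylsilyloxy)cyclopent-2-en-1-one
Conditions: Et3SiOTf, 2,6-lutidine, CH2Cl2, −78 → 0 °C
Reagents that add atoms: triethylsilyl trifluoromethanesulfonate, CC[Si](CC)(CC)OS(=O)(=O)C(F)(F)F
Why: The silyl triflate silylates the hindered tertiary alcohol, which blocks retro-aldol cleavage of the β-oxy aldehyde made next and protects the oxygen until the end.

**Step 5**
Reactants: 9 (5S)-5-[(2E)-but-2-en-1-yl]-2-chloro-3-ethoxy-5-(triethylsilyloxy)cyclopent-2-en-1-one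
Product: 11 2-[(1R)-3-chloro-4-ethoxy-2-oxo-1-(triethylsilyloxy)cyclopent-3-en-1-yl]acetaldehyde, via vicinal diol 10 (not isolated)
Conditions: OsO4 (2 mol %), NaIO4 (4 equiv), 2,6-lutidine, 1,4-dioxane/H2O 3:1, rt
Reagents that add atoms: sodium periodate, [Na+].[O-]I(=O)(=O)=O; water, O (oxygen enters through the catalytic OsO4 cycle)
Why: In this Lemieux–Johnson cleavage OsO4 dihydroxylates the electron-rich disubstituted alkene rather than the electron-poor tetrasubstituted chloro enol ether, and periodate cleaves the diol to the aldehyde; the descriptor changes from S to R only because of ligand priorities.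

**Step 6**
Reactants: 11 2-[(1R)-3-chloro-4-ethoxy-2-oxo-1-(triethylsilyloxy)cyclopent-3-en-1-yl]acetaldehyde; 12 hexyl(triphenyl)phosphonium bromide
Product: 13 (5S)-2-chloro-3-ethoxy-5-[(2Z)-oct-2-en-1-yl]-5-(triethylsilyloxy)cyclopent-2-en-1-one
Conditions: NaN(SiMe3)2, THF, 0 °C (ylide); add 11 at −78 °C → rt
Reagents that add atoms: none
Why: A lithium-free Wittig reaction of the non-stabilised ylide with the aliphatic aldehyde gives the Z alkene (14Z) under kinetic control, and the vinylogous ester carbonyl is inert to the ylide at low temperature.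

**Step 7**
Reactants: 13 (5S)-2-chloro-3-ethoxy-5-[(2Z)-oct-2-en-1-yl]-5-(triethylsilyloxy)cyclopent-2-en-1-one
Product: 15 (4S)-2-chloro-4-[(2Z)-oct-2-en-1-yl]-4-(triethylsilyloxy)cyclopent-2-en-1-one, via allylic alcohol 14 (not isolated)
Conditions: i-Bu2AlH, CH2Cl2, −78 °C; then 1 M HCl, THF, 0 °C
Reagents that add atoms: water, O
Why: In this Stork–Danheiser transposition, 1,2-reduction of the vinylogous ester and acid hydrolysis of the β-ethoxy allylic alcohol (loss of water and ethanol) move the carbonyl to C9, leaving chlorine on C10, the C10=C11 alkene and the quaternary centre untouched.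

**Step 8**
Reactants: 15 (4S)-2-chloro-4-[(2Z)-oct-2-en-1-yl]-4-(triethylsilyloxy)cyclopent-2-en-1-one
Product: 17 (Z)-[(2R)-4-chloro-2-[(2Z)-oct-2-en-1-yl]-5-oxo-2-(triethylsilyloxy)cyclopent-3-en-1-ylidene]methyl trifluoromethanesulfonate, via lithium formyl enolate 16 (not isolated)
Conditions: LiN(SiMe3)2, THF, −78 °C; HCO2CH2CF3, −78 °C; then PhNTf2, −78 → −20 °C; aq NH4Cl work-up
Reagents that add atoms: 2,2,2-trifluoroethyl formate, O=COCC(F)(F)F; N-phenylbis(trifluoromethanesulfonyl)imide, O=S(=O)(N(c1ccccc1)S(=O)(=O)C(F)(F)F)C(F)(F)F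
Why: Claisen formylation of the kinetic α'-enolate (C8) gives a lithium-chelated hydroxymethylene enolate whose two oxygens are held syn, and O-triflation of the less hindered formyl oxygen keeps this geometry, giving the Z enol triflate; at −78 °C the enolate does not expel the β-silyloxy group.

**Step 9**
Reactants: 18 methyl hex-5-ynoate
Product: 19 methyl (5Z)-6-(tributylstannyl)hex-5-enoate
Conditions: Bu3SnH, ZrCl4 (20 mol %), toluene, 0 °C
Reagents that add atoms: tributyltin hydride, CCCC[SnH](CCCC)CCCC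
Why: Lewis-acid-catalysed hydrostannation adds Sn–H anti across the terminal alkyne, giving the Z β-stannyl alkene.

**Step 10**
Reactants: 17 (Z)-[(2R)-4-chloro-2-[(2Z)-oct-2-en-1-yl]-5-oxo-2-(triethylsilyloxy)cyclopent-3-en-1-ylidene]methyl trifluoromethanesulfonate; 19 methyl (5Z)-6-(tributylstannyl)hex-5-enoate
Product: 20 methyl (5Z,7Z,12R,14Z)-10-chloro-9-oxo-12-(triethylsilyloxy)prosta-5,7,10,14-tetraenoate
Conditions: Pd2(dba)3 (2.5 mol %), AsPh3 (20 mol %), NMP, rt, dark
Reagents that add atoms: none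
Why: Stille coupling proceeds with retention at both sp2 carbons, so the Z triflate gives 7Z and the Z stannane gives 5Z under neutral room-temperature conditions; the vinyl chloride is not touched.

**Step 11**
Reactants: 20 methyl (5Z,7Z,12R,14Z)-10-chloro-9-oxo-12-(triethylsilyloxy)prosta-5,7,10,14-tetraenoate
Product: 21 methyl (5Z,7Z,12R,14Z)-10-chloro-12-hydroxy-9-oxoprosta-5,7,10,14-tetraenoate
Conditions: HF·pyridine, pyridine, THF, 0 °C
Reagents that add atoms: none
Why: Buffered fluoride-assisted desilylation frees the tertiary alcohol without base or heat, so the cross-conjugated dienone geometry and the C12 centre are preserved.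

**Compound list**
1 | 3-ethoxycyclopent-2-en-1-one | CCOC1=CC(=O)CC1 | starting material
2 | 3-ethoxy-5-(2,2,2-trifluoroacetyl)cyclopent-2-en-1-one (racemic, enolised) | CCOC1=CC(=O)C(C(=O)C(F)(F)F)C1 | intermediate
3 | 5-diazo-3-ethoxycyclopent-2-en-1-one | CCOC1=CC(=O)C(=[N+]=[N-])C1 | intermediate
4 | (S)-but-3-en-2-ol | C[C@H](O)C=C | starting material
5 | 2-[(2S)-but-3-en-2-yloxy]-4-ethoxycyclopenta-1,4-dien-1-ol | CCOC1=CC(O)=C(O[C@@H](C)C=C)C1 | intermediate
6 | (2S)-2-[(2E)-but-2-en-1-yl]-4-ethoxy-2-hydroxycyclopent-3-en-1-one | C/C=C/C[C@]1(O)C=C(OCC)CC1=O | intermediate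
7 | (5S)-5-[(2E)-but-2-en-1-yl]-3-ethoxy-5-hydroxycyclopent-2-en-1-one | C/C=C/C[C@]1(O)CC(OCC)=CC1=O | intermediate
8 | (5S)-5-[(2E)-but-2-en-1-yl]-2-chloro-3-ethoxy-5-hydroxycyclopent-2-en-1-one | C/C=C/C[C@]1(O)CC(OCC)=C(Cl)C1=O | intermediate
9 | (5S)-5-[(2E)-but-2-en-1-yl]-2-chloro-3-ethoxy-5-(triethylsilyloxy)cyclopent-2-en-1-one | C/C=C/C[C@]1(O[Si](CC)(CC)CC)CC(OCC)=C(Cl)C1=O | intermediate
10 | (5S)-2-chloro-5-(2,3-dihydroxybutyl)-3-ethoxy-5-(triethylsilyloxy)cyclopent-2-en-1-one (diol centres mixed) | CC(O)C(O)C[C@]1(O[Si](CC)(CC)CC)CC(OCC)=C(Cl)C1=O | intermediate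
11 | 2-[(1R)-3-chloro-4-ethoxy-2-oxo-1-(triethylsilyloxy)cyclopent-3-en-1-yl]acetaldehyde | O=CC[C@]1(O[Si](CC)(CC)CC)CC(OCC)=C(Cl)C1=O | intermediate
12 | hexyl(triphenyl)phosphonium bromide | CCCCCC[P+](c1ccccc1)(c1ccccc1)c1ccccc1.[Br-] | starting material
13 | (5S)-2-chloro-3-ethoxy-5-[(2Z)-oct-2-en-1-yl]-5-(triethylsilyloxy)cyclopent-2-en-1-one | CCCCC/C=C\C[C@]1(O[Si](CC)(CC)CC)CC(OCC)=C(Cl)C1=O | intermediate
14 | (5S)-2-chloro-3-ethoxy-5-[(2Z)-oct-2-en-1-yl]-5-(triethylsilyloxy)cyclopent-2-en-1-ol (carbinol epimers) | CCCCC/C=C\C[C@]1(O[Si](CC)(CC)CC)CC(OCC)=C(Cl)C1O | intermediate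
15 | (4S)-2-chloro-4-[(2Z)-oct-2-en-1-yl]-4-(triethylsilyloxy)cyclopent-2-en-1-one | CCCCC/C=C\C[C@@]1(O[Si](CC)(CC)CC)C=C(Cl)C(=O)C1 | intermediate
16 | lithium (Z)-[(2R)-4-chloro-2-[(2Z)-oct-2-en-1-yl]-5-oxo-2-(triethylsilyloxy)cyclopent-3-en-1-ylidene]methanolate | CCCCC/C=C\C[C@@]1(O[Si](CC)(CC)CC)C=C(Cl)C(=O)/C1=C\[O-].[Li+] | intermediate
17 | (Z)-[(2R)-4-chloro-2-[(2Z)-oct-2-en-1-yl]-5-oxo-2-(triethylsilyloxy)cyclopent-3-en-1-ylidene]methyl trifluoromethanesulfonate | CCCCC/C=C\C[C@@]1(O[Si](CC)(CC)CC)C=C(Cl)C(=O)/C1=C\OS(=O)(=O)C(F)(F)F | intermediate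
18 | methyl hex-5-ynoate | C#CCCCC(=O)OC | starting material
19 | methyl (5Z)-6-(tributylstannyl)hex-5-enoate | CCCC[Sn](CCCC)(CCCC)/C=C\CCCC(=O)OC | intermediate
20 | methyl (5Z,7Z,12R,14Z)-10-chloro-9-oxo-12-(triethylsilyloxy)prosta-5,7,10,14-tetraenoate | CCCCC/C=C\C[C@@]1(O[Si](CC)(CC)CC)C=C(Cl)C(=O)/C1=C\C=C/CCCC(=O)OC | intermediate
21 | methyl (5Z,7Z,12R,14Z)-10-chloro-12-hydroxy-9-oxoprosta-5,7,10,14-tetraenoate | CCCCC/C=C\C[C@@]1(O)C=C(Cl)C(=O)/C1=C\C=C/CCCC(=O)OC | target

**Step count and risks**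
Total step count: 11. Longest linear sequence: 10 steps (steps 1–8, 10 and 11); step 9 makes the side-chain stannane.

The three steps most likely to fail:

Step 2. The enol 5 may ketonise before it rearranges, or the carbenoid may be consumed in other ways. The fallback sets out from 3 (with 4) and comes back at 7. Insertion is run with Rh2(OAc)4 in CH2Cl2 at rt and the ketonised insertion product 5-[(2S)-but-3-en-2-yloxy]-3-ethoxycyclopent-2-en-1-one F1 is isolated. It is re-enolised with LiN(SiMe3)2 in the presence of Me3SiCl (THF, −78 °C) to [2-[(2S)-but-3-en-2-yloxy]-4-ethoxycyclopenta-1,4-dien-1-yl]oxy-trimethylsilane F2. Warming F2 in toluene to 60 °C brings about the same chair [3,3] rearrangement with the oxygen already silylated and gives (2S)-2-[(2E)-but-2-en-1-yl]-4-ethoxy-2-(trimethylsilyloxy)cyclopent-3-en-1-one F3. K2CO3 in MeOH at 0 °C removes the silyl group and conjugates the enol ether to give 7.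

Step 8. Formylation of the β-silyloxy enolate may be accompanied by elimination, and the triflate may form as an E/Z mixture.

Step 10. The Z triflate or the Z,Z-dienone may isomerise under palladium, and the stannane may transfer slowly. The fallback sets out from 17 (with 18) and comes back at 20. Sonogashira coupling of 17 with 18 (PdCl2(PPh3)2, CuI, i-Pr2NEt, THF, 0 °C) gives methyl (7Z,12R,14Z)-10-chloro-9-oxo-12-(triethylsilyloxy)prosta-7,10,14-trien-5-ynoate F4. Semihydrogenation of the alkyne (H2, Pd/CaCO3 poisoned with Pb(OAc)2, quinoline, EtOAc, rt, stopped at 1 equiv) forms the 5Z alkene and gives 20.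

**Further compounds**
F1 | step 2 | 5-[(2S)-but-3-en-2-yloxy]-3-ethoxycyclopent-2-en-1-one | CCOC1=CC(=O)C(O[C@@H](C)C=C)C1
F2 | step 2 | [2-[(2S)-but-3-en-2-yloxy]-4-ethoxycyclopenta-1,4-dien-1-yl]oxy-trimethylsilane | CCOC1=CC(O[Si](C)(C)C)=C(O[C@@H](C)C=C)C1
F3 | step 2 | (2S)-2-[(2E)-but-2-en-1-yl]-4-ethoxy-2-(trimethylsilyloxy)cyclopent-3-en-1-one | C/C=C/C[C@]1(O[Si](C)(C)C)C=C(OCC)CC1=O
F4 | step 10 | methyl (7Z,12R,14Z)-10-chloro-9-oxo-12-(triethylsilyloxy)prosta-7,10,14-trien-5-ynoate | CCCCC/C=C\C[C@@]1(O[Si](CC)(CC)CC)C=C(Cl)C(=O)/C1=C\C#CCCCC(=O)OC
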